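The numbers belong to no real substance; what happens was integrated by code.

If the free catalyst dies while it works, the first thing to count is how many substrate lifetimes fit into one catalyst lifetime.

| flask | substrate | free catalyst | remark | time |
|---|---|---|---|---|
| Wednesday's | 0.091 M | 7.6 mM | one stirred flow tank at steady state, fed with the mixture as stated, mean residence time 8.0 min |  |
| Saturday's | 0.091 M (fed, over 6.40 min) | 7.6 mM | a stirred flask in which substrate is dosed at a steady rate over 6.40 min without added volume, worked up at 8.0 min | 8.0 min |
| Sunday's | 0.091 M | 7.6 mM | a closed flask charged with all of it at once and left for 8.0 min | 8.0 min |

1. the set-up with the highest amount of target at the outlet or at the end, in percent of the substrate put in ("none" if the first two lie within 2 percentage points) (Wednesday's / Saturday's / Sunday's / none)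
2. amount of target at the outlet or at the end, in percent of the substrate put in, Wednesday's
3. amount of target at the outlet or at the end, in percent of the substrate put in, Saturday's
4. amount of target at the outlet or at the end, in percent of the substrate put in, Sunday's

- the stated concentrations are those of everything mixed, before any reaction; amounts are the same in each set-up
- the feed brings no volume worth counting
- run time (Saturday's): 8.0 min

    substrate + free catalyst → free catalyst + target (k1 = 7.03 M⁻¹ s⁻¹)
    target ⇌ isomer of the product (K2 = 19, k2 = 0.00296 s⁻¹)
    free catalyst → spent catalyst (k3 = 0.0346 s⁻¹)

Free catalyst turns substrate into target, target slides reversibly to the isomer of the product, and free catalyst decays by itself to spent catalyst. So I took the catalyst's lifetime, 0.482 min, and the substrate's lifetime at the charged c(free catalyst), 0.312 min. Their ratio came to 1.54: this is the reach, the catalyst's lifetime counted in substrate lifetimes. The substrate's loss is pseudo-first-order, but with a fading rate, so in Sunday's flask I expected 21.4 % of it to remain.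

Target relaxes with a half-life of 3.71 min, both ways together. The catalyst's life is short beside the run, so I aged Sunday's target the whole 8.0 min, which kept 26.3 % of it and gave 20.7 %.

Saturday's substrate arrives over 13.3 catalyst lifetimes, so I counted one lifetime's dose as converted and got 1.98 %.

Wednesday's tank is fed fresh catalyst. Its reach, 1.46, leaves substrate at one part in 2.46, but the tank's mixed ages hold 43.1 % of the product as target. That gave 25.5 %, and my choice was Wednesday's.

The forecast gave 25.5 %, 2.5 % and 21.7 % for Wednesday's, Saturday's and Sunday's and chose Wednesday's, crediting the tank with "its fresher catalyst supply and its shorter average product age". Its figures for Saturday's and Sunday's stood above mine.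

The simulation gave 25.5 %, 2.56 % and 21.7 %, with Wednesday's ahead.

Sunday's flask had not come to rest at 8.00 min. Its substrate stood at 21 %, against 21.4 % from the reach, with free catalyst at 0 %, and at 80.0 min substrate still stood at 21.3 %. Target, though, fell to 3.93 % by then, while the isomer of the product rose to 74.7 %. An earlier reading overturned the forecast's choice: Sunday's flask read at 3.0 min held 49.2 % of target, above Wednesday's 25.5 %.

In the flask like Sunday's but with 0.019 M of free catalyst, the reach grew to 3.86, which leaves 2.11 % of the substrate. The run left 2.11 %, with 26.4 % of target.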